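1. C8 ketone ⇐ allylic C–H oxygenation of the C6=C7 alkene, run in the same flask as the C6=C7 ring-closing metathesis that forms the seven-membered ring.
2. Ester C–O bond ⇐ acylation of the C4 secondary carbinol with 3,4,5-trimethoxybenzoyl chloride, done before ring closure.
3. C3 tertiary carbinol ⇐ isopropyl addition to a cyclopentanone; C3a–C4 bond and C4 carbinol ⇐ aldol with 3-methylbut-3-enal.
4. C8a quaternary centre ⇐ copper-catalysed asymmetric conjugate methylation of 3-allylcyclopent-2-enone (from 3-ethoxycyclopent-2-enone).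
5. Ring order: the five-membered ring is bought as the cyclopentenone; the seven-membered ring is closed last.

Assumption: positions are cited in the azulene numbering of the target (C3 carbinol with isopropyl, C3a, C4 ester carbinol, C6 methyl, C8 ketone, C8a methyl), and the antipode of the chiral ligand in step 3 is the one that gives the (R) quaternary centre drawn.

Step 1
Reactants: 1 3-ethoxycyclopent-2-en-1-one
Product: 3 3-(prop-2-en-1-yl)cyclopent-2-en-1-one, via tertiary carbinol adduct 2 (not isolated)
Conditions: allylMgBr (1.2 equiv), Et2O/THF, −78 to 0 °C; then 1 M HCl, 0 °C, 15 min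
Reagents that add atoms: allylmagnesium bromide C=CC[Mg]Br; water O
Why: Stork–Danheiser sequence, in which 1,2-addition to the vinylogous ester carbonyl and cold acid hydrolysis/dehydration transpose the carbonyl to give the 3-substituted enone while the skipped alkene stays out of conjugation.

Step 2
Reactants: 4 3-methylbut-3-en-1-ol
Product: 5 3-methylbut-3-enal
Conditions: Dess–Martin periodinane (1.1 equiv), CH2Cl2, 0 °C; cold NaHCO3 wash; used at once as a dried solution
Reagents that add atoms: none
Why: Dess–Martin oxidation of the primary alcohol under near-neutral conditions stops at the β,γ-unsaturated aldehyde without moving the alkene into conjugation.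

Step 3
Reactants: 3 3-(prop-2-en-1-yl)cyclopent-2-en-1-one, 5 3-methylbut-3-enal
Product: 7 (2S,3R)-2-[(1S)-1-hydroxy-3-methylbut-3-en-1-yl]-3-methyl-3-(prop-2-en-1-yl)cyclopentan-1-one, via dimethylaluminium enolate 6 (not isolated)
Conditions: AlMe3 (1.3 equiv), Cu(OTf)2 (5 mol%), chiral binaphthol-based phosphoramidite ligand (10 mol%), Et2O, −30 °C; then 5 (1.5 equiv), −78 °C; aq. Rochelle salt
Reagents that add atoms: trimethylaluminium C[Al](C)C
Why: Copper-catalysed asymmetric conjugate addition sets the quaternary centre under ligand control, and the regiodefined aluminium enolate then undergoes an aldol addition through a closed chair (Zimmerman–Traxler) transition state in which the aldehyde approaches anti to the larger allyl arm (syn to methyl) and the E-enolate gives the anti (1S) carbinol.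

Step 4
Reactants: 7 (2S,3R)-2-[(1S)-1-hydroxy-3-methylbut-3-en-1-yl]-3-methyl-3-(prop-2-en-1-yl)cyclopentan-1-one
Product: 8 (1R,2S,3R)-2-[(1S)-1-hydroxy-3-methylbut-3-en-1-yl]-3-methyl-1-(propan-2-yl)-3-(prop-2-en-1-yl)cyclopentan-1-ol
Conditions: iPrMgCl (4 equiv), anhydrous CeCl3 (4 equiv), THF, −78 to −20 °C; aq. NH4Cl
Reagents that add atoms: isopropylmagnesium chloride CC(C)[Mg]Cl
Why: Chelation-assisted organocerium 1,2-addition (Imamoto conditions), in which the metal alkoxide of the neighbouring carbinol holds the ketone and isopropyl enters from the ring face opposite the C2 side chain, so the new tertiary hydroxyl is cis to that chain (1R).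

Step 5
Reactants: 8 (1R,2S,3R)-2-[(1S)-1-hydroxy-3-methylbut-3-en-1-yl]-3-methyl-1-(propan-2-yl)-3-(prop-2-en-1-yl)cyclopentan-1-ol, 9 3,4,5-trimethoxybenzoyl chloride
Product: 10 (1S)-1-[(1S,2R,5R)-2-hydroxy-5-methyl-2-(propan-2-yl)-5-(prop-2-en-1-yl)cyclopentyl]-3-methylbut-3-en-1-yl 3,4,5-trimethoxybenzoate
Conditions: 9 (1.3 equiv), Et3N (2 equiv), DMAP (0.2 equiv), CH2Cl2, 0 °C to rt
Reagents that add atoms: none
Why: DMAP-catalysed acylation forms the ester C–O bond at the secondary carbinol with retention, the hindered tertiary alcohol being unreactive.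

Step 6
Reactants: 10 (1S)-1-[(1S,2R,5R)-2-hydroxy-5-methyl-2-(propan-2-yl)-5-(prop-2-en-1-yl)cyclopentyl]-3-methylbut-3-en-1-yl 3,4,5-trimethoxybenzoate
Product: 12 (3R,3aS,4S,8aS)-3-hydroxy-6,8a-dimethyl-8-oxo-3-(propan-2-yl)-1,2,3,3a,4,5,8,8a-octahydroazulen-4-yl 3,4,5-trimethoxybenzoate (CNP0218356.1), via ring-closed ester 11 (not isolated)
Conditions: second-generation Hoveyda–Grubbs catalyst RuCl2(H2IMes)(=CH-C6H4-2-OiPr) (5 mol%), 1,2-dichloroethane (5 mM), 60 °C, argon sparge; then tBuOOH (5.5 M in decane, 4 equiv), 40 °C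
Reagents that add atoms: tert-butyl hydroperoxide CC(C)(C)OO
Why: Proposed new method: single-flask ring-closing metathesis then ruthenium-mediated allylic C–H oxygenation, in which RCM of the allyl and methallyl arms (already trans on the cyclopentane, so no stereocentre is touched) closes the trans-fused cycloheptene and the spent ruthenium alkylidene, converted by tBuOOH into oxo/tert-butylperoxy ruthenium species, abstracts the C8 allylic hydrogen (C5–H2 is inductively deactivated by the vicinal aroyloxy group, the C6 methyl is primary) and delivers oxygen there to give the enone; closest known reaction type is ruthenium/tBuOOH allylic oxidation of trisubstituted cycloalkenes to enones and metathesis–oxidation tandems run on cyclic allyl ethers.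

Compound list
1 | 3-ethoxycyclopent-2-en-1-one | CCOC1=CC(=O)CC1 | starting material
2 | 3-ethoxy-1-(prop-2-en-1-yl)cyclopent-2-en-1-ol (racemic) | CCOC1=CC(O)(CC=C)CC1 | intermediate
3 | 3-(prop-2-en-1-yl)cyclopent-2-en-1-one | C=CCC1=CC(=O)CC1 | intermediate
4 | 3-methylbut-3-en-1-ol | CC(=C)CCO | starting material
5 | 3-methylbut-3-enal | CC(=C)CC=O | intermediate
6 | dimethylaluminium (3R)-3-methyl-3-(prop-2-en-1-yl)cyclopent-1-en-1-olate | C=CC[C@@]1(C)CCC(O[Al](C)C)=C1 | intermediate
7 | (2S,3R)-2-[(1S)-1-hydroxy-3-methylbut-3-en-1-yl]-3-methyl-3-(prop-2-en-1-yl)cyclopentan-1-one | O[C@@H](CC(C)=C)[C@H]1C(=O)CC[C@]1(C)CC=C | intermediate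
8 | (1R,2S,3R)-2-[(1S)-1-hydroxy-3-methylbut-3-en-1-yl]-3-methyl-1-(propan-2-yl)-3-(prop-2-en-1-yl)cyclopentan-1-ol | O[C@@H](CC(C)=C)[C@H]1[C@](O)(C(C)C)CC[C@]1(C)CC=C | intermediate
9 | 3,4,5-trimethoxybenzoyl chloride | COc1cc(C(Cl)=O)cc(OC)c1OC | starting material
10 | (1S)-1-[(1S,2R,5R)-2-hydroxy-5-methyl-2-(propan-2-yl)-5-(prop-2-en-1-yl)cyclopentyl]-3-methylbut-3-en-1-yl 3,4,5-trimethoxybenzoate | COc1cc(C(=O)O[C@@H](CC(C)=C)[C@H]2[C@](O)(C(C)C)CC[C@]2(C)CC=C)cc(OC)c1OC | intermediate
11 | (3R,3aS,4S,8aR)-3-hydroxy-6,8a-dimethyl-3-(propan-2-yl)-1,2,3,3a,4,5,8,8a-octahydroazulen-4-yl 3,4,5-trimethoxybenzoate | COc1cc(C(=O)O[C@H]2CC(C)=CC[C@@]3(C)CC[C@@](O)(C(C)C)[C@H]23)cc(OC)c1OC | intermediate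
12 | (3R,3aS,4S,8aS)-3-hydroxy-6,8a-dimethyl-8-oxo-3-(propan-2-yl)-1,2,3,3a,4,5,8,8a-octahydroazulen-4-yl 3,4,5-trimethoxybenzoate (CNP0218356.1) | COc1cc(C(=O)O[C@H]2CC(C)=CC(=O)[C@@]3(C)CC[C@@](O)(C(C)C)[C@H]23)cc(OC)c1OC | target

Total step count: 6. Longest linear sequence: 5 steps (1, 3, 4, 5, 6); step 2 is a one-step side branch.

Steps most likely to fail

Step 6 (the proposed new step). The ruthenium residue may not turn over as an oxidant, or may oxygenate C5 or the C6 methyl instead of C8. The fallback uses known chemistry and separates the two events. It sets out from 10: RCM alone with the same catalyst gives 11, which is isolated. Oxidation of 11 with stoichiometric CrO3/3,5-dimethylpyrazole (CH2Cl2, −20 °C), a chromium ene-type pathway known to favour the allylic methylene remote from an acyloxy group, or with catalytic Rh2(caprolactamate)4/tBuOOH, then gives 12. It comes back to the route at 12 and makes no compound outside the list (F0).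

Step 3. The basic aluminium enolate may deprotonate the doubly activated α-position of 5 instead of adding to it. The face selectivity at the ring carbon also rests only on allyl being larger than methyl, so it may be modest. The fallback sets out from 3: after the same conjugate methylation, enolate 6 is silylated with Me3SiOTf to the isolable silyl enol ether trimethyl{[(3R)-3-methyl-3-(prop-2-en-1-yl)cyclopent-1-en-1-yl]oxy}silane F1. A TiCl4-promoted Mukaiyama aldol of F1 with 5 (CH2Cl2, −78 °C, open transition state, no basic enolate present) comes back to the route at 7. Any ring epimer is removed by chromatography at 7 or 8.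

Step 4. A secondary alkyl organometallic can reduce or enolise the hindered ketone, or trigger retro-aldol cleavage. The fallback sets out from 7 and closes the ring first: RCM (second-generation Hoveyda–Grubbs catalyst, CH2Cl2, 40 °C) gives the bicyclic hydroxy ketone (3aS,4S,8aR)-4-hydroxy-6,8a-dimethyl-2,3a,4,5,8,8a-hexahydroazulen-3(1H)-one F2. Isopropenylmagnesium bromide/CeCl3 (an sp2 nucleophile that cannot transfer a β-hydride) adds from the face opposite the angular methyl to give (3S,3aS,4S,8aR)-6,8a-dimethyl-3-(prop-1-en-2-yl)-1,2,3,3a,4,5,8,8a-octahydroazulene-3,4-diol F3. Hydrogenation of the 1,1-disubstituted alkene only (H2, RhCl(PPh3)3, benzene) gives (3R,3aS,4S,8aR)-6,8a-dimethyl-3-(propan-2-yl)-1,2,3,3a,4,5,8,8a-octahydroazulene-3,4-diol F4. Acylation of F4 with 9 (Et3N, DMAP) comes back to the route at 11, which is oxidised as in the second stage of step 6.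

Further compounds
F1 | step 3 | trimethyl{[(3R)-3-methyl-3-(prop-2-en-1-yl)cyclopent-1-en-1-yl]oxy}silane | C=CC[C@@]1(C)CCC(O[Si](C)(C)C)=C1
F2 | step 4 | (3aS,4S,8aR)-4-hydroxy-6,8a-dimethyl-2,3a,4,5,8,8a-hexahydroazulen-3(1H)-one | O[C@H]1CC(C)=CC[C@@]2(C)CCC(=O)[C@H]12
F3 | step 4 | (3S,3aS,4S,8aR)-6,8a-dimethyl-3-(prop-1-en-2-yl)-1,2,3,3a,4,5,8,8a-octahydroazulene-3,4-diol | O[C@H]1CC(C)=CC[C@@]2(C)CC[C@@](O)(C(C)=C)[C@H]12
F4 | step 4 | (3R,3aS,4S,8aR)-6,8a-dimethyl-3-(propan-2-yl)-1,2,3,3a,4,5,8,8a-octahydroazulene-3,4-diol | O[C@H]1CC(C)=CC[C@@]2(C)CC[C@@](O)(C(C)C)[C@H]12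
F0 | step 6 | none | none
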